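Numbering follows the cembrane skeleton (ring C1–C14; lactone O on C14, α-carbon C15 on C1, acetate on C13, epoxide C3–C4). Everything rests on forming C1–C15 while C13–C14–C1=C2 sit in a temporary six-membered lactone (O13–C3=O). An O14-bound phosphonoacetate adds intramolecularly to C1 of this dihydropyranone: the γ-lactone ring (O14, C14, C1, C15, C16) closes, C1 is set because only the cis-fused bicycle can form, and C15 keeps a phosphonate that finally delivers the exocyclic methylene. The step exploits the cis ring fusion at C1/C14 and the oxygen on C13. The precursor is a small furfural-derived pyranone; C3 then grows the chain and metathesis at C10=C11 closes the macrocycle.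

Key step: step 6

Assumption: the Luche reduction in step 4 is taken to deliver hydride anti to the C13 side chain of the nearly planar ene-dione, giving the cis (13,14-syn) alcohol.

Step 1
Reactants: 1 furfural; 2 (Z)-crotylboronic acid pinacol ester
Product: 3 (1R,2S)-1-(furan-2-yl)-2-methylbut-3-en-1-ol
Conditions: (R)-TRIP phosphoric acid (5 mol%), 4 Å MS, toluene, −30 °C; aq. work-up
Reagents that add atoms: none
Why: Chiral phosphoric acid-catalysed crotylboration through a closed chair transition state should turn the Z-geometry of 2 into the syn C12/C13 relationship while the (R)-catalyst (sense assigned by analogy with aryl aldehydes) selects the aldehyde face that gives the (1R,2S) alcohol.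

Step 2
Reactants: 3 (1R,2S)-1-(furan-2-yl)-2-methylbut-3-en-1-ol
Product: 4 (2R)-2-[(2S)-but-3-en-2-yl]-6-hydroxy-2H-pyran-3(6H)-one (anomer mixture)
Conditions: NBS, NaHCO3, NaOAc, THF–H2O (4:1), 0 °C
Reagents that add atoms: water, O
Why: Achmatowicz rearrangement (bromination of the electron-rich furan, hydration, ring expansion) should give the pyranone with C13 untouched, the isolated vinyl group reacting far more slowly than the furan.

Step 3
Reactants: 4 (2R)-2-[(2S)-but-3-en-2-yl]-6-hydroxy-2H-pyran-3(6H)-one
Product: 5 (6R)-6-[(2S)-but-3-en-2-yl]-2H-pyran-2,5(6H)-dione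
Conditions: CrO3, H2SO4, H2O, acetone, 0 °C
Reagents that add atoms: none
Why: Jones oxidation of the allylic lactol should give the δ-lactone carbonyl (C3) that later activates C1, without touching the vinyl group.

Step 4
Reactants: 5 (6R)-6-[(2S)-but-3-en-2-yl]-2H-pyran-2,5(6H)-dione
Product: 6 (5R,6R)-6-[(2S)-but-3-en-2-yl]-5-hydroxy-5,6-dihydro-2H-pyran-2-one (5,6-cis)
Conditions: NaBH4, CeCl3·7H2O, MeOH–CH2Cl2, −78 °C
Reagents that add atoms: none
Why: Luche 1,2-reduction should attack the C14 ketone anti to the C13 side chain, setting C14 cis to it (the 13,14-syn relationship of the target).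

Step 5
Reactants: 6 (5R,6R)-6-[(2S)-but-3-en-2-yl]-5-hydroxy-5,6-dihydro-2H-pyran-2-one; 7 (diethoxyphosphoryl)acetic acid
Product: 8 (5R,6R)-6-[(2S)-but-3-en-2-yl]-2-oxo-5,6-dihydro-2H-pyran-5-yl (diethoxyphosphoryl)acetate
Conditions: DCC, DMAP (cat.), CH2Cl2, 0 °C to rt
Reagents that add atoms: none
Why: Steglich esterification of the secondary allylic alcohol places the C15–C16 unit on O14 with retention at C14.

Step 6
Reactants: 8 (5R,6R)-6-[(2S)-but-3-en-2-yl]-2-oxo-5,6-dihydro-2H-pyran-5-yl (diethoxyphosphoryl)acetate
Product: 9 cis-fused bicyclic bis-lactone phosphonate: γ-lactone O14–C16(=O)–C15H[P(O)(OEt)2]–C1–C14 fused at C1–C14 to δ-lactone O13–C3(=O)–C2H2–C1–C14–C13, (S)-but-3-en-2-yl on C13; C1, C12, C13, C14 as in the target, C15 epimers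
Conditions: KOtBu (1.05 equiv), THF, −78 to 0 °C; AcOH quench
Reagents that add atoms: none
Why: Deprotonation of the phosphonoacetate CH2 (the most acidic site) gives a stabilised carbanion that adds to C1, the β-carbon of the unsaturated δ-lactone, and proton transfer from the new C15–H to the lactone enolate makes the addition irreversible. The closest known reaction type is the intramolecular Michael addition of γ-(phosphonoacetoxy) enones that forms the first half of telescoped Michael/olefination routes to cis-fused α-methylene-γ-butyrolactones. The γ-lactone ring (O14, C16, C15, C1, C14) closes in the 5-exo-trig mode. C1 is controlled by C14: the tether on O14 can reach C1 only from the face of the ring alkene that carries O14, and because C13–C14–C1–C2 are held in the six-membered lactone the product must be the cis-fused bicycle (C2 and C13 cis on the new lactone, as in the target), while C15 forms as a mixture that converges in step 15. The step needs conjugate addition to outrun base-induced elimination or ring opening of the acyloxy lactone, which the low pKa of the phosphonoacetate, one equivalent of base and low temperature should secure; the vinyl group is inert.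

Step 7
Reactants: 9 cis-fused bicyclic bis-lactone phosphonate
Product: 11 α-phosphono-γ-lactone diol: C14 carries the (1R,2S)-1-hydroxy-2-methylbut-3-enyl chain (C13–OH), C1 carries CH2–CH(OH)–C(CH3)=CH2 (C2–C5, C18); C3 and C15 epimers, via lactol 10 (not isolated)
Conditions: NaH (1.05 equiv), THF, 0 °C; i-Bu2AlH (1.2 equiv), −78 °C; CH2=C(CH3)MgBr (3 equiv), −78 to 0 °C; aq. NH4Cl
Reagents that add atoms: isopropenylmagnesium bromide, CC(=C)[Mg]Br
Why: With the phosphonolactone masked as its sodium enolate, i-Bu2AlH should reduce only the δ-lactone to the lactolate, whose aldehyde form is trapped by Grignard 1,2-addition; the C3 carbinol centre is left uncontrolled because step 8 destroys it.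

Step 8
Reactants: 11 α-phosphono-γ-lactone diol
Product: 12 ethyl ester: as 11 but C1 carries CH2–CH=C(CH3)–CH2CH2–CO2Et with E-C3=C4 (C7 ester); C13–OH free
Conditions: CH3C(OEt)3, EtCO2H (cat.), xylene, 140 °C (EtOH distilled off); aq. AcOH work-up, then K2CO3, EtOH, rt
Reagents that add atoms: triethyl orthoacetate, CCOC(C)(OCC)OCC
Why: Johnson–Claisen rearrangement through a chair transition state with the C2 substituent equatorial should give the E-C3=C4 alkene from either C3 epimer and add C6–C7, the basic ethanol treatment returning any C13 orthoester or acetate to the alcohol.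

Step 9
Reactants: 12 ethyl ester with E-C3=C4
Product: 13 (3R,4R)-epoxy ester (trisubstituted C3–C4 epoxide, otherwise as 12)
Conditions: D-fructose-derived Shi ketone (30 mol%), KHSO5 (as Oxone), NaHCO3 buffer (pH 8), Bu4NHSO4, MeCN–CH2(OMe)2–H2O, 0 °C
Reagents that add atoms: potassium peroxymonosulfate, [K+].[O-]S(=O)(=O)OO
Why: Shi epoxidation through the spiro dioxirane transition state should oxidise only the trisubstituted C3=C4 alkene (the monosubstituted vinyl group is a poor substrate) and the catalyst should set C3 and C4 as (3R,4R), the near-neutral buffer keeping the phosphonate protonated.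

Step 10
Reactants: 13 (3R,4R)-epoxy ester
Product: 15 isopropenyl carbinol: C1 chain ends in CH2CH2–CH(OH)–C(CH3)=CH2 (C5–C9, C19); C7 epimers, via aldehyde 14 (not isolated)
Conditions: NaH (1.05 equiv), THF, 0 °C; i-Bu2AlH (2.3 equiv), −78 °C; CH2=C(CH3)MgBr (2 equiv), −78 to 0 °C; aq. NH4Cl
Reagents that add atoms: isopropenylmagnesium bromide, CC(=C)[Mg]Br
Why: Enolate-protected partial reduction of the ethyl ester and in situ Grignard addition to the aldehyde should give the allylic alcohol without opening the trisubstituted epoxide; the C7 centre is irrelevant because step 12 removes it.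

Step 11
Reactants: 15 isopropenyl carbinol
Product: 16 diacetate (C7–OAc and C13–OAc)
Conditions: Ac2O, pyridine, DMAP (cat.), CH2Cl2, 0 °C to rt
Reagents that add atoms: acetic anhydride, CC(=O)OC(C)=O
Why: Acetylation by nucleophilic catalysis makes the C7 allylic leaving group and installs the C13 acetate of the target with retention.

Step 12
Reactants: 16 diacetate
Product: 17 triene: C1 chain ends in (E)-CH=C(CH3)–CH2–CH=CH2 (C7=C8, C9, C10 and one extra CH2)
Conditions: Bu3SnCH=CH2, Pd2(dba)3 (5 mol%), PPh3, LiCl, DMF, 40 °C
Reagents that add atoms: tributyl(vinyl)stannane, C=C[Sn](CCCC)(CCCC)CCCC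
Why: Stille-type allylic substitution should ionise only the allylic C7 acetate to a 2-methyl π-allyl palladium complex in which the C6 chain prefers the syn position, and vinyl transfer to the less hindered CH2 terminus (C9) then gives the E-C7=C8 alkene from both C7 epimers.

Step 13
Reactants: 17 triene
Product: 18 macrocycle: target skeleton with C15H–P(O)(OEt)2 in place of the methylene and an extra C10=C11 double bond (E/Z mixture)
Conditions: second-generation Grubbs catalyst (10 mol%), CH2Cl2 (1 mM), 40 °C
Reagents that add atoms: none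
Why: Ring-closing metathesis between the two monosubstituted alkenes should close the 14-membered ring at C10=C11, remote from all stereocentres, the trisubstituted alkene being inert and the alkene geometry irrelevant.

Step 14
Reactants: 18 macrocyclic diene phosphonate
Product: 19 saturated macrocycle: target with C15H–P(O)(OEt)2 in place of the exocyclic methylene
Conditions: 2-nitrobenzenesulfonohydrazide, Et3N, CH2Cl2, rt
Reagents that add atoms: none
Why: Diimide generated in situ should reduce the 1,2-disubstituted C10=C11 alkene by concerted syn hydrogen transfer much faster than the trisubstituted C7=C8 alkene, leaving epoxide, acetate and lactone untouched.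

Step 15
Reactants: 19 saturated macrocyclic phosphonate
Product: 20 eupalmerin acetate
Conditions: K2CO3, aq. CH2O (37%), THF, 0 °C to rt
Reagents that add atoms: formaldehyde, C=O
Why: Horner–Wadsworth–Emmons olefination of the phosphonate-stabilised lactone anion with formaldehyde should convert both C15 epimers into the exocyclic C15=C17 methylene under conditions mild enough for acetate and epoxide.

Compound list
1 | furfural | O=Cc1ccco1 | starting material
2 | (Z)-crotylboronic acid pinacol ester | C/C=C\CB1OC(C)(C)C(C)(C)O1 | starting material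
3 | (1R,2S)-1-(furan-2-yl)-2-methylbut-3-en-1-ol | o1cccc1[C@H](O)[C@@H](C)C=C | intermediate
4 | (2R)-2-[(2S)-but-3-en-2-yl]-6-hydroxy-2H-pyran-3(6H)-one | O=C1C=CC(O)O[C@@H]1[C@@H](C)C=C | intermediate
5 | (6R)-6-[(2S)-but-3-en-2-yl]-2H-pyran-2,5(6H)-dione | O=C1C=CC(=O)O[C@@H]1[C@@H](C)C=C | intermediate
6 | (5R,6R)-6-[(2S)-but-3-en-2-yl]-5-hydroxy-5,6-dihydro-2H-pyran-2-one | O=C1C=C[C@@H](O)[C@@H]([C@@H](C)C=C)O1 | intermediate
7 | (diethoxyphosphoryl)acetic acid | OC(=O)CP(=O)(OCC)OCC | starting material
8 | (5R,6R)-6-[(2S)-but-3-en-2-yl]-2-oxo-5,6-dihydro-2H-pyran-5-yl (diethoxyphosphoryl)acetate | O=C1C=C[C@@H](OC(=O)CP(=O)(OCC)OCC)[C@@H]([C@@H](C)C=C)O1 | intermediate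
9 | cis-fused γ-lactone/δ-lactone phosphonate (C1–C15 bond formed) | CCOP(=O)(OCC)C1C(=O)O[C@H]2[C@@H]([C@@H](C)C=C)OC(=O)C[C@@H]12 | intermediate
10 | lactol of 9 (C3 hemiacetal) | CCOP(=O)(OCC)C1C(=O)O[C@H]2[C@@H]([C@@H](C)C=C)OC(O)C[C@@H]12 | intermediate
11 | α-phosphono-γ-lactone diol with isopropenyl carbinol at C3 | CCOP(=O)(OCC)C1C(=O)O[C@@H]([C@H](O)[C@@H](C)C=C)[C@H]1CC(O)C(C)=C | intermediate
12 | ethyl ester with E-C3=C4 (C7 ester) | CCOP(=O)(OCC)C1C(=O)O[C@@H]([C@H](O)[C@@H](C)C=C)[C@H]1C/C=C(\C)CCC(=O)OCC | intermediate
13 | (3R,4R)-epoxy ethyl ester | CCOP(=O)(OCC)C1C(=O)O[C@@H]([C@H](O)[C@@H](C)C=C)[C@H]1C[C@H]2O[C@]2(C)CCC(=O)OCC | intermediate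
14 | (3R,4R)-epoxy C7 aldehyde | CCOP(=O)(OCC)C1C(=O)O[C@@H]([C@H](O)[C@@H](C)C=C)[C@H]1C[C@H]2O[C@]2(C)CCC=O | intermediate
15 | epoxy isopropenyl carbinol (C7–OH) | CCOP(=O)(OCC)C1C(=O)O[C@@H]([C@H](O)[C@@H](C)C=C)[C@H]1C[C@H]2O[C@]2(C)CCC(O)C(C)=C | intermediate
16 | diacetate (C7–OAc, C13–OAc) | CCOP(=O)(OCC)C1C(=O)O[C@@H]([C@H](OC(C)=O)[C@@H](C)C=C)[C@H]1C[C@H]2O[C@]2(C)CCC(OC(C)=O)C(C)=C | intermediate
17 | triene with E-C7=C8 and allyl terminus | CCOP(=O)(OCC)C1C(=O)O[C@@H]([C@H](OC(C)=O)[C@@H](C)C=C)[C@H]1C[C@H]2O[C@]2(C)CC/C=C(\C)CC=C | intermediate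
18 | 14-membered macrocycle with C10=C11 and C15 phosphonate | CCOP(=O)(OCC)C1C(=O)O[C@H]2[C@H](OC(C)=O)[C@@H](C)C=CC/C(C)=C/CC[C@@]3(C)O[C@@H]3C[C@@H]12 | intermediate
19 | 10,11-saturated macrocyclic C15 phosphonate | CCOP(=O)(OCC)C1C(=O)O[C@H]2[C@H](OC(C)=O)[C@@H](C)CCC/C(C)=C/CC[C@@]3(C)O[C@@H]3C[C@@H]12 | intermediate
20 | eupalmerin acetate | C=C1C(=O)O[C@H]2[C@H](OC(C)=O)[C@@H](C)CCC/C(C)=C/CC[C@@]3(C)O[C@@H]3C[C@@H]12 | target

Total step count: 15. Longest linear sequence: 15 steps (1 to 20).

Steps most likely to fail:

Step 6 (key step). Base-induced elimination of the O14 carboxylate (vinylogous deprotonation at C14) or ring opening of the acyloxy lactone may compete with conjugate addition. The fallback sets out from 8: silylation (TMSCl, Et3N) should give the trimethylsilyl ketene acetal of 8 F1, and catalytic TMSOTf in CH2Cl2 at −78 °C should trigger an intramolecular Mukaiyama–Michael addition under non-basic conditions; aqueous work-up comes back to the route at 9.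

Step 9. Under the buffered peroxide conditions the phosphonate-stabilised carbanion may be oxidised, or the catalyst may turn over poorly, which would erode stereocontrol. The fallback sets out from 12: neutral epoxidation with dimethyldioxirane in acetone at −20 °C, where no carbanion is present, should give 13 together with the (3S,4S)-epoxide diastereomer F2; the two are separated by chromatography and the route is rejoined at 13.

Step 7. Chemoselectivity between the two lactones may be lost, or the lactolate may be over-reduced to the diol. The fallback sets out from 9: after enolisation of the phosphonolactone with i-PrMgCl, aminolysis of the δ-lactone with MeNH(OMe)·HCl should give the Weinreb amide F3; CH2=C(CH3)MgBr should convert it into the isopropenyl ketone F4, and Luche reduction (NaBH4, CeCl3·7H2O) comes back to the route at 11.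

Further compounds
F1 | step 6 | trimethylsilyl ketene acetal of ester 8 | O=C1C=C[C@@H](OC(O[Si](C)(C)C)=CP(=O)(OCC)OCC)[C@@H]([C@@H](C)C=C)O1
F2 | step 9 | (3S,4S)-epoxide diastereomer of 13 | CCOP(=O)(OCC)C1C(=O)O[C@@H]([C@H](O)[C@@H](C)C=C)[C@H]1C[C@@H]2O[C@@]2(C)CCC(=O)OCC
F3 | step 7 | C3 Weinreb amide from δ-lactone opening of 9 | CCOP(=O)(OCC)C1C(=O)O[C@@H]([C@H](O)[C@@H](C)C=C)[C@H]1CC(=O)N(C)OC
F4 | step 7 | C3 isopropenyl ketone | CCOP(=O)(OCC)C1C(=O)O[C@@H]([C@H](O)[C@@H](C)C=C)[C@H]1CC(=O)C(C)=C
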